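The seven-membered ring (C3a–C4–C5–C6–C7–C8–C8a of the octahydroazulene) is traced back to a cyclobutanone fused to the cyclopentane ring. The acyloxy carbon C4 is the former carbonyl carbon, C8 its α-carbon, and C5=C6(CH3)–C7 a pendant vinyl iodide. One Dowd–Beckwith three-carbon ring expansion by the vinyl radical turns this bicyclo[3.2.0]heptanone into the cis-fused 6-methylcyclohept-5-en-4-one. It exploits the cis C3a–H/C8a–CH3 junction, the quaternary C8a and the allylic C4–O/C5=C6 array. The cyclobutanone comes from dichloroketene and an (R)-allylic silyl ether, whose oxygen later becomes the C3 carbinol.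

Key step: step 8

Remark: compound 12 is carried as a mixture of C7 epimers, because this carbon becomes the C8 methylene of the azulene; its SMILES therefore has no descriptor at that atom. TBS = tert-butyldimethylsilyl, TIPS = triisopropylsilyl.

Step 1
Reactants: 1 3-methylcyclopent-2-en-1-one
Product: 2 (R)-3-methylcyclopent-2-en-1-ol
Conditions: (S)-Me-CBS (10 mol %), BH3·SMe2, THF, −20 °C; MeOH quench
Reagents that add atoms: none
Why: Corey–Bakshi–Shibata reduction; the catalyst should treat the alkenyl flank as the large group and deliver hydride to one carbonyl face, setting the (R)-carbinol under reagent control.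

Step 2
Reactants: 2 (R)-3-methylcyclopent-2-en-1-ol
Product: 3 (R)-tert-butyldimethyl[(3-methylcyclopent-2-en-1-yl)oxy]silane
Conditions: TBSCl, imidazole, DMF, rt
Reagents that add atoms: tert-butyldimethylsilyl chloride CC(C)(C)[Si](C)(C)Cl
Why: standard silylation of a secondary alcohol; the bulky silyl ether should later shield one alkene face and survive zinc, LDA and tin hydride.

Step 3
Reactants: 3 (R)-tert-butyldimethyl[(3-methylcyclopent-2-en-1-yl)oxy]silane
Product: 5 (1R,4R,5R)-4-(TBSO)-7,7-dichloro-1-methylbicyclo[3.2.0]heptan-6-one, via dichloroketene 4 (not isolated)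
Conditions: Cl3CCOCl, Zn(Cu), Et2O, 0 °C → rt
Reagents that add atoms: trichloroacetyl chloride ClC(=O)C(Cl)(Cl)Cl
Why: thermal ketene–alkene [2+2] cycloaddition; it is suprafacial on the alkene (cis ring fusion, C1 and C5 set together), the carbonyl carbon should bond to the less substituted alkene carbon, and the ketene should approach anti to the allylic OTBS group.

Step 4
Reactants: 5 (1R,4R,5R)-4-(TBSO)-7,7-dichloro-1-methylbicyclo[3.2.0]heptan-6-one
Product: 6 (1S,4R,5R)-4-(TBSO)-1-methylbicyclo[3.2.0]heptan-6-one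
Conditions: Zn dust, AcOH, rt
Reagents that add atoms: none
Why: reductive dechlorination of an α,α-dichlorocyclobutanone with zinc, the standard follow-up of a dichloroketene cycloaddition, which should leave the stereocenters and the silyl ether untouched.

Step 5
Reactants: 7 prop-2-yn-1-ol
Product: 9 (Z)-3-iodo-2-methylprop-2-en-1-ol, via bromomagnesium (Z)-3-(bromomagnesio)-2-methylprop-2-en-1-olate 8 (not isolated)
Conditions: MeMgBr (2.5 equiv), CuI (10 mol %), THF, −10 °C → rt; then I2, −78 → 0 °C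
Reagents that add atoms: methylmagnesium bromide C[Mg]Br; iodine II
Why: copper-catalysed anti carbomagnesiation of the propargylic alkoxide gives a chelated vinylmagnesium species, and iodinolysis with retention should give the (Z)-vinyl iodide.

Step 6
Reactants: 9 (Z)-3-iodo-2-methylprop-2-en-1-ol
Product: 10 (Z)-3-bromo-1-iodo-2-methylprop-1-ene
Conditions: CBr4, PPh3, CH2Cl2, 0 °C
Reagents that add atoms: carbon tetrabromide BrC(Br)(Br)Br
Why: Appel bromination of a primary allylic alcohol, which should leave the vinyl iodide unchanged.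

Step 7
Reactants: 6 (1S,4R,5R)-4-(TBSO)-1-methylbicyclo[3.2.0]heptan-6-one; 10 (Z)-3-bromo-1-iodo-2-methylprop-1-ene
Product: 12 (1S,4R,5R)-4-(TBSO)-7-[(2Z)-3-iodo-2-methylprop-2-en-1-yl]-1-methylbicyclo[3.2.0]heptan-6-one as a mixture of C7 epimers, via lithium enolate of the cyclobutanone 11 (not isolated)
Conditions: LDA, THF, −78 °C; then 10, DMPU, −78 → −30 °C
Reagents that add atoms: none
Why: kinetic enolate alkylation with a reactive allylic bromide; only the C7 methylene can be deprotonated, since an enolate toward the ring-fusion carbon C5 would be a strained bridgehead-type cyclobutene, and the new C7 center need not be controlled.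

Step 8
Reactants: 12 (1S,4R,5R)-4-(TBSO)-7-[(2Z)-3-iodo-2-methylprop-2-en-1-yl]-1-methylbicyclo[3.2.0]heptan-6-one
Product: 13 (3R,3aR,8aR)-3-(TBSO)-6,8a-dimethyl-2,3,3a,7,8,8a-hexahydroazulen-4(1H)-one
Conditions: Bu3SnH (1.3 equiv), AIBN (cat.), PhH (0.005 M), 80 °C, syringe-pump addition
Reagents that add atoms: none
Why: Bu3Sn• abstracts iodine to give a configurationally labile σ-vinyl radical, which should add 5-exo-trig to the strained cyclobutanone carbonyl; the resulting tricyclic alkoxy radical should undergo β-scission of the bond shared by the four- and five-membered rings (C6–C7 of 12), and the secondary C8 radical is then reduced by Bu3SnH. The closest known reaction type is the Dowd–Beckwith three-carbon ring expansion of fused cyclobutanones, run here with an sp2 radical so that the C5=C6 double bond arrives already conjugated to the new C4 ketone. The seven-membered ring is thus closed by a radical 5-exo-trig addition to C=O followed by fragmentation of the temporary cyclobutane, a net insertion of C5–C6–C7 between the carbonyl carbon and its α-carbon. No stereocenter is created: the cis C3a–H/C8a–CH3 junction is inherited from step 3, the C7 center of 12 becomes the C8 methylene, and the neutral conditions should leave the epimerisable C3a untouched. The step needs cyclisation to outrun direct reduction of the vinyl radical, which high dilution with slow tin hydride addition and the electrophilic strained carbonyl should secure; it also needs cleavage of the internal rather than the outer cyclobutane bond, which release of the fused-ring strain and formation of the conjugated enone should favour.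

Step 9
Reactants: 13 (3R,3aR,8aR)-3-(TBSO)-6,8a-dimethyl-2,3,3a,7,8,8a-hexahydroazulen-4(1H)-one
Product: 14 (3R,3aS,4R,8aR)-3-(TBSO)-6,8a-dimethyl-1,2,3,3a,4,7,8,8a-octahydroazulen-4-ol
Conditions: NaBH4, CeCl3·7H2O, MeOH, −78 °C
Reagents that add atoms: none
Why: Luche 1,2-reduction of the enone; hydride should arrive on the convex face of the cis-fused bicycle (the face of C3a–H), which places the new hydroxyl on the concave face, cis to C3 across the seven-membered ring (4R).

Step 10
Reactants: 15 3-hydroxy-4-methoxybenzoic acid (isovanillic acid)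
Product: 17 4-methoxy-3-[(triisopropylsilyl)oxy]benzoic acid, via triisopropylsilyl 4-methoxy-3-[(triisopropylsilyl)oxy]benzoate 16 (not isolated)
Conditions: TIPSCl (2.2 equiv), imidazole, DMF, rt; then AcOH, THF/H2O, rt
Reagents that add atoms: triisopropylsilyl chloride CC(C)[Si](Cl)(C(C)C)C(C)C
Why: double silylation followed by selective hydrolysis of the labile silyl ester should leave the phenol masked as a robust aryl TIPS ether.

Step 11
Reactants: 14 (3R,3aS,4R,8aR)-3-(TBSO)-6,8a-dimethyl-1,2,3,3a,4,7,8,8a-octahydroazulen-4-ol; 17 4-methoxy-3-[(triisopropylsilyl)oxy]benzoic acid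
Product: 18 (3R,3aS,4R,8aR)-3-(TBSO)-6,8a-dimethyl-1,2,3,3a,4,7,8,8a-octahydroazulen-4-yl 4-methoxy-3-[(triisopropylsilyl)oxy]benzoate
Conditions: DCC, DMAP, CH2Cl2, rt
Reagents that add atoms: none
Why: Steglich esterification of the only free hydroxyl, with retention at C4 because the C–O bond of the alcohol is not broken.

Step 12
Reactants: 18 (3R,3aS,4R,8aR)-3-(TBSO)-6,8a-dimethyl-1,2,3,3a,4,7,8,8a-octahydroazulen-4-yl 4-methoxy-3-[(triisopropylsilyl)oxy]benzoate
Product: 19 (3R,3aR,4R,8aR)-3-hydroxy-6,8a-dimethyl-1,2,3,3a,4,7,8,8a-octahydroazulen-4-yl 4-methoxy-3-[(triisopropylsilyl)oxy]benzoate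
Conditions: CSA, MeOH/CH2Cl2, 0 °C → rt
Reagents that add atoms: none
Why: acid-catalysed methanolysis should remove a secondary alkyl TBS ether much faster than a hindered aryl TIPS ether, so that only the C3 hydroxyl is freed.

Step 13
Reactants: 19 (3R,3aR,4R,8aR)-3-hydroxy-6,8a-dimethyl-1,2,3,3a,4,7,8,8a-octahydroazulen-4-yl 4-methoxy-3-[(triisopropylsilyl)oxy]benzoate
Product: 20 (3aS,4R,8aR)-6,8a-dimethyl-3-oxo-1,2,3,3a,4,7,8,8a-octahydroazulen-4-yl 4-methoxy-3-[(triisopropylsilyl)oxy]benzoate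
Conditions: Dess–Martin periodinane, NaHCO3, CH2Cl2, 0 °C → rt
Reagents that add atoms: none
Why: Dess–Martin oxidation of the secondary alcohol under buffered, non-basic conditions should give the C3 ketone without epimerising C3a or eliminating the β-acyloxy group.

Step 14
Reactants: 20 (3aS,4R,8aR)-6,8a-dimethyl-3-oxo-1,2,3,3a,4,7,8,8a-octahydroazulen-4-yl 4-methoxy-3-[(triisopropylsilyl)oxy]benzoate
Product: 21 (3R,3aS,4R,8aR)-3-hydroxy-6,8a-dimethyl-3-(propan-2-yl)-1,2,3,3a,4,7,8,8a-octahydroazulen-4-yl 4-methoxy-3-[(triisopropylsilyl)oxy]benzoate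
Conditions: iPrMgCl, LaCl3·2LiCl, THF, −78 → 0 °C
Reagents that add atoms: isopropylmagnesium chloride CC(C)[Mg]Cl
Why: lanthanide-promoted Grignard 1,2-addition, chosen to suppress enolisation, β-elimination and reduction; the nucleophile should attack the cyclopentanone from the convex face, anti to the C4 acyloxy group on the adjacent C3a, so that the hydroxyl ends cis to C4 (3R), while the hindered electron-rich aryl ester should be spared at low temperature.

Step 15
Reactants: 21 (3R,3aS,4R,8aR)-3-hydroxy-6,8a-dimethyl-3-(propan-2-yl)-1,2,3,3a,4,7,8,8a-octahydroazulen-4-yl 4-methoxy-3-[(triisopropylsilyl)oxy]benzoate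
Product: 22 (3R,3aS,4R,8aR)-3-hydroxy-6,8a-dimethyl-3-(propan-2-yl)-1,2,3,3a,4,7,8,8a-octahydroazulen-4-yl 3-hydroxy-4-methoxybenzoate
Conditions: TBAF, AcOH, THF, 0 °C
Reagents that add atoms: none
Why: fluoride should cleave the aryl silyl ether rapidly, and buffering with acetic acid should prevent acyl migration or ester cleavage.

Compound list
1 | 3-methylcyclopent-2-en-1-one | CC1=CC(=O)CC1 | starting material
2 | (R)-3-methylcyclopent-2-en-1-ol | O[C@H]1C=C(C)CC1 | intermediate
3 | (R)-tert-butyldimethyl[(3-methylcyclopent-2-en-1-yl)oxy]silane | CC(C)(C)[Si](C)(C)O[C@H]1C=C(C)CC1 | intermediate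
4 | dichloroketene | ClC(Cl)=C=O | intermediate
5 | (1R,4R,5R)-4-[(tert-butyldimethylsilyl)oxy]-7,7-dichloro-1-methylbicyclo[3.2.0]heptan-6-one | CC(C)(C)[Si](C)(C)O[C@H]1[C@@H]2C(=O)C(Cl)(Cl)[C@]2(C)CC1 | intermediate
6 | (1S,4R,5R)-4-[(tert-butyldimethylsilyl)oxy]-1-methylbicyclo[3.2.0]heptan-6-one | CC(C)(C)[Si](C)(C)O[C@H]1[C@@H]2C(=O)C[C@]2(C)CC1 | intermediate
7 | prop-2-yn-1-ol | C#CCO | starting material
8 | bromomagnesium (Z)-3-(bromomagnesio)-2-methylprop-2-en-1-olate | Br[Mg]OC/C(C)=C\[Mg]Br | intermediate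
9 | (Z)-3-iodo-2-methylprop-2-en-1-ol | OC/C(C)=C\I | intermediate
10 | (Z)-3-bromo-1-iodo-2-methylprop-1-ene | BrC/C(C)=C\I | intermediate
11 | lithium enolate of cyclobutanone 6 (C6=C7 enolate) | [Li+].CC(C)(C)[Si](C)(C)O[C@H]1[C@@H]2C([O-])=C[C@]2(C)CC1 | intermediate
12 | (1S,4R,5R)-4-[(tert-butyldimethylsilyl)oxy]-7-[(2Z)-3-iodo-2-methylprop-2-en-1-yl]-1-methylbicyclo[3.2.0]heptan-6-one (C7 epimers) | CC(C)(C)[Si](C)(C)O[C@H]1[C@@H]2C(=O)C(C/C(C)=C\I)[C@]2(C)CC1 | intermediate
13 | (3R,3aR,8aR)-3-[(tert-butyldimethylsilyl)oxy]-6,8a-dimethyl-2,3,3a,7,8,8a-hexahydroazulen-4(1H)-one | CC(C)(C)[Si](C)(C)O[C@H]1[C@@H]2C(=O)C=C(C)CC[C@]2(C)CC1 | intermediate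
14 | (3R,3aS,4R,8aR)-3-[(tert-butyldimethylsilyl)oxy]-6,8a-dimethyl-1,2,3,3a,4,7,8,8a-octahydroazulen-4-ol | CC(C)(C)[Si](C)(C)O[C@H]1[C@@H]2[C@H](O)C=C(C)CC[C@]2(C)CC1 | intermediate
15 | 3-hydroxy-4-methoxybenzoic acid (isovanillic acid) | COc1ccc(C(=O)O)cc1O | starting material
16 | triisopropylsilyl 4-methoxy-3-[(triisopropylsilyl)oxy]benzoate | COc1ccc(C(=O)O[Si](C(C)C)(C(C)C)C(C)C)cc1O[Si](C(C)C)(C(C)C)C(C)C | intermediate
17 | 4-methoxy-3-[(triisopropylsilyl)oxy]benzoic acid | COc1ccc(C(=O)O)cc1O[Si](C(C)C)(C(C)C)C(C)C | intermediate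
18 | (3R,3aS,4R,8aR)-3-[(tert-butyldimethylsilyl)oxy]-6,8a-dimethyl-1,2,3,3a,4,7,8,8a-octahydroazulen-4-yl 4-methoxy-3-[(triisopropylsilyl)oxy]benzoate | CC(C)(C)[Si](C)(C)O[C@H]1[C@@H]2[C@H](OC(=O)c3ccc(OC)c(O[Si](C(C)C)(C(C)C)C(C)C)c3)C=C(C)CC[C@]2(C)CC1 | intermediate
19 | (3R,3aR,4R,8aR)-3-hydroxy-6,8a-dimethyl-1,2,3,3a,4,7,8,8a-octahydroazulen-4-yl 4-methoxy-3-[(triisopropylsilyl)oxy]benzoate | O[C@H]1[C@@H]2[C@H](OC(=O)c3ccc(OC)c(O[Si](C(C)C)(C(C)C)C(C)C)c3)C=C(C)CC[C@]2(C)CC1 | intermediate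
20 | (3aS,4R,8aR)-6,8a-dimethyl-3-oxo-1,2,3,3a,4,7,8,8a-octahydroazulen-4-yl 4-methoxy-3-[(triisopropylsilyl)oxy]benzoate | O=C1[C@@H]2[C@H](OC(=O)c3ccc(OC)c(O[Si](C(C)C)(C(C)C)C(C)C)c3)C=C(C)CC[C@]2(C)CC1 | intermediate
21 | (3R,3aS,4R,8aR)-3-hydroxy-6,8a-dimethyl-3-(propan-2-yl)-1,2,3,3a,4,7,8,8a-octahydroazulen-4-yl 4-methoxy-3-[(triisopropylsilyl)oxy]benzoate | CC(C)[C@@]1(O)[C@@H]2[C@H](OC(=O)c3ccc(OC)c(O[Si](C(C)C)(C(C)C)C(C)C)c3)C=C(C)CC[C@]2(C)CC1 | intermediate
22 | (3R,3aS,4R,8aR)-3-hydroxy-6,8a-dimethyl-3-(propan-2-yl)-1,2,3,3a,4,7,8,8a-octahydroazulen-4-yl 3-hydroxy-4-methoxybenzoate | COc1ccc(C(=O)O[C@@H]2C=C(C)CC[C@]3(C)CC[C@@](O)(C(C)C)[C@H]23)cc1O | target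

Total step count: 15. Longest linear sequence: 12 steps (steps 1, 2, 3, 4, 7, 8, 9, 11, 12, 13, 14, 15).

Steps most likely to fail

Step 8. Hydrogen transfer from the tin hydride to the vinyl radical may outrun its addition to the carbonyl group, so that simple deiodination competes with ring expansion. The fallback sets out from 12 and separates bond formation from fragmentation. An intramolecular Nozaki–Hiyama–Kishi reaction (CrCl2, cat. NiCl2, DMF) should add the vinyl iodide to the cyclobutanone carbonyl in a two-electron step and give the tricyclic cyclobutanol 3-[(tert-butyldimethylsilyl)oxy]-6,9-dimethyltricyclo[5.3.0.0^2,6]dec-9-en-1-ol F1. Its alkoxy radical, generated under Suárez conditions (PhI(OAc)2, I2, hν, cyclohexane), should cleave the internal cyclobutane bond and be trapped as the iodo enone 3-[(tert-butyldimethylsilyl)oxy]-8-iodo-6,8a-dimethyl-2,3,3a,7,8,8a-hexahydroazulen-4(1H)-one F2. Reductive removal of iodine (Bu3SnH, AIBN) comes back to the route at 13.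

Step 14. Enolisation toward C3a with loss of the β-acyloxy group, or attack of the Grignard reagent on the aryl ester, may consume ketone 20. The fallback sets out from 14 and installs the isopropyl group before the ester. Silylation of the C4 hydroxyl (TIPSOTf, 2,6-lutidine) should give the bis-silyl ether 3-[(tert-butyldimethylsilyl)oxy]-6,8a-dimethyl-4-[(triisopropylsilyl)oxy]-1,2,3,3a,4,7,8,8a-octahydroazulene F3. Selective acid methanolysis of the TBS ether (CSA, MeOH) should give the alcohol 6,8a-dimethyl-4-[(triisopropylsilyl)oxy]-1,2,3,3a,4,7,8,8a-octahydroazulen-3-ol F4, and Dess–Martin oxidation the β-silyloxy ketone 6,8a-dimethyl-4-[(triisopropylsilyl)oxy]-2,3,3a,4,7,8-hexahydroazulen-3(8aH)-one F5. Addition of iPrMgCl/LaCl3·2LiCl from the convex face should give the tertiary alcohol 6,8a-dimethyl-3-(propan-2-yl)-4-[(triisopropylsilyl)oxy]-1,2,3,3a,4,7,8,8a-octahydroazulen-3-ol F6, and TBAF the diol (3R,3aS,4R,8aR)-6,8a-dimethyl-3-(propan-2-yl)-1,2,3,3a,4,7,8,8a-octahydroazulene-3,4-diol F7. Steglich esterification with 17 (DCC, DMAP) should acylate only the secondary allylic hydroxyl and comes back to the route at 21.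

Step 9. Facial selectivity may be poor or reversed if the angular C8a methyl group, which sits on the convex face, hinders hydride approach more than the cyclopentane ring does. The fallback sets out from 13. If the reduction gives mainly the epimeric alcohol (3R,3aS,4S,8aR)-3-[(tert-butyldimethylsilyl)oxy]-6,8a-dimethyl-1,2,3,3a,4,7,8,8a-octahydroazulen-4-ol F8, this is esterified with acid 17 under Mitsunobu conditions (PPh3, DIAD, THF). The C–O bond is then formed with inversion instead of retention, and the sequence comes back to the route at 18.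

Further compounds
F1 | step 8 | 3-[(tert-butyldimethylsilyl)oxy]-6,9-dimethyltricyclo[5.3.0.0^2,6]dec-9-en-1-ol (ring A as in 12; C1/C7 fusion epimers) | CC(C)(C)[Si](C)(C)O[C@H]1[C@@H]2C3(O)C=C(C)CC3[C@]2(C)CC1
F2 | step 8 | 3-[(tert-butyldimethylsilyl)oxy]-8-iodo-6,8a-dimethyl-2,3,3a,7,8,8a-hexahydroazulen-4(1H)-one (C8 epimers; other centers as in 13) | CC(C)(C)[Si](C)(C)O[C@H]1[C@@H]2C(=O)C=C(C)CC(I)[C@]2(C)CC1
F3 | step 14 | 3-[(tert-butyldimethylsilyl)oxy]-6,8a-dimethyl-4-[(triisopropylsilyl)oxy]-1,2,3,3a,4,7,8,8a-octahydroazulene (configuration as in 14) | CC(C)(C)[Si](C)(C)O[C@H]1[C@@H]2[C@H](O[Si](C(C)C)(C(C)C)C(C)C)C=C(C)CC[C@]2(C)CC1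
F4 | step 14 | 6,8a-dimethyl-4-[(triisopropylsilyl)oxy]-1,2,3,3a,4,7,8,8a-octahydroazulen-3-ol (configuration as in 14) | O[C@H]1[C@@H]2[C@H](O[Si](C(C)C)(C(C)C)C(C)C)C=C(C)CC[C@]2(C)CC1
F5 | step 14 | 6,8a-dimethyl-4-[(triisopropylsilyl)oxy]-2,3a,4,7,8,8a-hexahydroazulen-3(1H)-one (configuration as in 14) | O=C1[C@@H]2[C@H](O[Si](C(C)C)(C(C)C)C(C)C)C=C(C)CC[C@]2(C)CC1
F6 | step 14 | 6,8a-dimethyl-3-(propan-2-yl)-4-[(triisopropylsilyl)oxy]-1,2,3,3a,4,7,8,8a-octahydroazulen-3-ol (configuration as in 21) | CC(C)[C@@]1(O)[C@@H]2[C@H](O[Si](C(C)C)(C(C)C)C(C)C)C=C(C)CC[C@]2(C)CC1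
F7 | step 14 | (3R,3aS,4R,8aR)-6,8a-dimethyl-3-(propan-2-yl)-1,2,3,3a,4,7,8,8a-octahydroazulene-3,4-diol | CC(C)[C@@]1(O)[C@@H]2[C@H](O)C=C(C)CC[C@]2(C)CC1
F8 | step 9 | (3R,3aS,4S,8aR)-3-[(tert-butyldimethylsilyl)oxy]-6,8a-dimethyl-1,2,3,3a,4,7,8,8a-octahydroazulen-4-ol | CC(C)(C)[Si](C)(C)O[C@H]1[C@@H]2[C@@H](O)C=C(C)CC[C@]2(C)CC1
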